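(All runs stem from a simulated flask for an exercise.)

Take the flask as a clock.

| flask | substrate | coupling partner | time |
|---|---|---|---|
| alpha | 0.150 M | 0.300 M |  |
| zeta | 0.0600 M | 0.210 M |  |
| epsilon | 0.150 M | 0.600 M |  |
| eta | 0.0750 M | 0.0990 M | 78 min |

| run | time / min | [target] / M |
|---|---|---|
| alpha run | 5.9 | 0.0131 |
| alpha run | 18 | 0.0341 |
| alpha run | 34 | 0.0494 |
| alpha run | 55 | 0.0608 |
| alpha run | 78 | 0.0649 |
| zeta run | 5.9 | 0.0036 |
| zeta run | 18 | 0.0106 |
| zeta run | 34 | 0.0169 |
| zeta run | 55 | 0.0219 |
| zeta run | 78 | 0.0257 |
| epsilon run | 5.9 | 0.0251 |
| epsilon run | 18 | 0.0593 |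
| epsilon run | 34 | 0.0809 |
| epsilon run | 55 | 0.0916 |
| epsilon run | 78 | 0.0926 |

(standard deviation of a reading: 4 × 10⁻⁴ M)

* apparent order in [coupling partner] of the starting rate, round the charge of the alpha run (the rate where two percent of its substrate have turned into target)
* apparent order in [substrate] of the starting rate, round the charge of the alpha run (the rate where two percent of its substrate have turned into target) (one fixed amount of target, the same in the runs compared)
* target in the eta run at 78 min, as a share of the substrate charged

- Overall: substrate + coupling partner -> target.
- Constant volume, constant temperature.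
- An order is taken over about fifteen percent of the charge, up and down.

What do the earliest readings say? Twice the coupling partner, from alpha to epsilon at equal substrate, raises the reading at 5.9 min by a factor 1.92, an order of 0.938. Divided by both charges, the first readings of alpha and zeta give 0.0493 M⁻¹ min⁻¹ and 0.0484 M⁻¹ min⁻¹, so I take the rate as k·c(substrate)·c(coupling partner), first order in each.

Can that constant simply be run on to 78 min? No. In zeta at 78 min, the integrated second-order law needs 2.86 M⁻¹. Call this the clock reading, the time integral of k that the law demands for the target found. It is a mean pace of 0.0366 M⁻¹ min⁻¹, slower than the early 0.0493 M⁻¹ min⁻¹.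

Why should the clock of zeta serve eta? That is the weak spot. At the same time, alpha reads 2.15 M⁻¹ and epsilon 1.76 M⁻¹, both less than zeta, so the clock differs from charge to charge. Eta, with less coupling partner than zeta, may read somewhat higher, but zeta has less coupling partner than alpha and epsilon, so I take its reading.

Putting the reading of zeta into eta, where substrate is the limiting reagent, I get 22.7%. The forecast says 1 and 1 for the orders and 23.5% for eta, between 20.5% and 26%, above my figure, taking the clock of zeta, “perhaps 3.1 given the milder conditions”.

The flask gives 1.0 and 1.0 for the orders and 23.4% for eta, and the epsilon rate over the alpha rate, both where the same amount has been made, is 2.0.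

    substrate + coupling partner ⇌ target + by-product (0.05652 M⁻¹ min⁻¹, 0.09000 M⁻¹ min⁻¹)
    2 substrate → homo dimer (0.01380 M⁻¹ min⁻¹)
    coupling partner → lost reagent (0.006600 min⁻¹)

Read backwards, 23.4% puts the clock of eta at 2.97 M⁻¹, a little ahead of zeta. In epsilon the target made comes to a quarter of the substrate charged at 9.35 min, with the clock at 0.496 M⁻¹, so its pace up to then is 0.0530 M⁻¹ min⁻¹, faster than the 0.0366 M⁻¹ min⁻¹ of zeta over its whole 78 min.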